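**Strategy.** Ring B is taken apart at the C1–C8a bond. Ring B is ring A plus the chain C1–C2–C3–C4, anchored to ring A through C8a and C4a; bonding C4 to C1 instead turns that chain into a cyclobutane, a rigid ring on which the C1, C2 and C3 stereocentres are fixed all-trans before ring B exists. In a single operation zerovalent palladium inserts into a C8a triflate, opens the strained C4–C1 bond of the tertiary cyclobutanol and couples C1 to C8a with retention, which expands the four-membered ring into the 4-tetralone. The precursor is a 1-(ring A aryl)-2-guaiacyl-3,4-bis(benzyloxymethyl)cyclobutanol, assembled from a keteniminium [2+2] cyclobutanone and an ortho-metalated ring A phenol ether.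

Key step: step 10

Numbering: aryltetralin numbering is used throughout (C1 carries ring C, C2 and C3 carry the CH2OH groups, C4 is the benzylic CH2, ring A is C4a–C8a).

Auxiliary: the enantiomer of trans-2,5-dimethylpyrrolidine is chosen so that its amide steers the cycloaddition to the (2R,3S,4S) ketone.

**Step 1**
Reactants: 1 [4-(benzyloxy)-3-methoxyphenyl]acetic acid; 2 trans-2,5-dimethylpyrrolidine, its enantiomer chosen for ketone 9
Product: 4 2-[4-(benzyloxy)-3-methoxyphenyl]-1-(trans-2,5-dimethylpyrrolidin-1-yl)ethan-1-one, via acid chloride 3 (not isolated)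
Conditions: (COCl)2, DMF (cat.), CH2Cl2, 0 °C → rt; then 2, pyridine, CH2Cl2, 0 °C → rt
Reagents that add atoms: none
Why: Acyl chloride formation followed by Schotten–Baumann-type N-acylation of the secondary amine should give the amide, pyridine (not a trialkylamine) limiting ketene formation from the arylacetyl chloride and the auxiliary stereocentres staying untouched.

**Step 2**
Reactants: 5 (E)-1,4-dibromobut-2-ene
Product: 6 (E)-1,4-bis(benzyloxy)but-2-ene
Conditions: BnOH, NaH, THF/DMF, 0 °C → rt
Reagents that add atoms: benzyl alcohol, OCc1ccccc1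
Why: A double Williamson ether synthesis (SN2 at the two primary allylic bromides by sodium benzyloxide) should give the symmetrical diether with the E geometry unchanged.

**Step 3**
Reactants: 4 2-[4-(benzyloxy)-3-methoxyphenyl]-1-(trans-2,5-dimethylpyrrolidin-1-yl)ethan-1-one; 6 (E)-1,4-bis(benzyloxy)but-2-ene
Product: 9 (2R,3S,4S)-2-[4-(benzyloxy)-3-methoxyphenyl]-3,4-bis[(benzyloxy)methyl]cyclobutan-1-one, via keteniminium triflate 7 (not isolated), via cyclobutaniminium triflate 8 (not isolated)
Conditions: Tf2O, 2,6-di-tert-butyl-4-methylpyridine, 6 (3 equiv), ClCH2CH2Cl, 0 → 80 °C; then aq. NaHCO3, CH2Cl2, 40 °C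
Reagents that add atoms: water, O
Why: In this keteniminium [2+2] cycloaddition the amide is converted into keteniminium 7, which adds suprafacially to the symmetrical E-alkene (no regiochemical issue; the C3/C4 trans relationship comes from the alkene geometry, the absolute sense from the C2-symmetric auxiliary shielding one face of the C=N+ unit), and hydrolysis of iminium 8 under mild base should leave the epimerisable aryl-bearing C2 in the thermodynamically preferred all-trans arrangement.

**Step 4**
Reactants: 10 3-hydroxy-4,5-dimethoxybenzaldehyde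
Product: 11 3,4-dimethoxy-5-[(triisopropylsilyl)oxy]benzaldehyde
Conditions: TIPSCl, imidazole, DMF, rt
Reagents that add atoms: chlorotriisopropylsilane, CC(C)[Si](Cl)(C(C)C)C(C)C
Why: Standard silyl ether formation on the phenol should install a bulky, non-coordinating group that later shields the neighbouring ring position (the future C8) during metalation.

**Step 5**
Reactants: 11 3,4-dimethoxy-5-[(triisopropylsilyl)oxy]benzaldehyde
Product: 13 3,4-dimethoxy-5-[(triisopropylsilyl)oxy]phenol, via aryl formate 12 (not isolated)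
Conditions: mCPBA, CH2Cl2, 0 °C → rt; then Et3N, MeOH, rt
Reagents that add atoms: 3-chloroperoxybenzoic acid, OOC(=O)c1cccc(Cl)c1
Why: In this Baeyer–Villiger (Dakin-type) oxidation the electron-rich aryl group with its para-methoxy substituent should migrate in preference to hydride, and the aryl formate is cleaved by a mild methanolysis that spares the aryl silyl ether.

**Step 6**
Reactants: 13 3,4-dimethoxy-5-[(triisopropylsilyl)oxy]phenol
Product: 14 2-{3,4-dimethoxy-5-[(triisopropylsilyl)oxy]phenoxy}oxane (racemic tetrahydropyranyl ether)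
Conditions: 3,4-dihydro-2H-pyran, PPTS (cat.), CH2Cl2, rt
Reagents that add atoms: 3,4-dihydro-2H-pyran, C1=COCCC1
Why: Acid-catalysed addition of the phenol to the enol ether (tetrahydropyranyl acetal formation) should give a base-stable, lithium-coordinating ortho-directing group that can later be removed at nearly neutral pH without an oxidant.

**Step 7**
Reactants: 14 2-{3,4-dimethoxy-5-[(triisopropylsilyl)oxy]phenoxy}oxane; 9 (2R,3S,4S)-2-[4-(benzyloxy)-3-methoxyphenyl]-3,4-bis[(benzyloxy)methyl]cyclobutan-1-one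
Product: 17 (1S,2R,3S,4S)-2-[4-(benzyloxy)-3-methoxyphenyl]-3,4-bis[(benzyloxy)methyl]-1-{2,3-dimethoxy-6-(oxan-2-yloxy)-4-[(triisopropylsilyl)oxy]phenyl}cyclobutan-1-ol (two epimers at the acetal carbon), via aryllithium 15 (not isolated), via arylcerium dichloride 16 (not isolated)
Conditions: 14 (2 equiv), n-BuLi, THF, 0 °C; CeCl3, THF, −78 °C; then 9, −78 → −40 °C; aq. NH4Cl
Reagents that add atoms: none
Why: Directed ortho-metalation followed by 1,2-addition of an organocerium reagent: lithiation should occur at the one ring position flanked by two coordinating oxygens (the acetal and a methoxy group), the site next to the bulky silyl ether being shielded, and the weakly basic arylcerium should add to the strained, enolisable ketone from the face opposite its two α-substituents, which sets a carbinol centre (OH cis to both) that is removed again in step 10.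

**Step 8**
Reactants: 17 the tetrahydropyranyl-protected cyclobutanol
Product: 18 (1S,2R,3S,4S)-2-[4-(benzyloxy)-3-methoxyphenyl]-3,4-bis[(benzyloxy)methyl]-1-{6-hydroxy-2,3-dimethoxy-4-[(triisopropylsilyl)oxy]phenyl}cyclobutan-1-ol
Conditions: PPTS (cat.), MeOH/THF, rt
Reagents that add atoms: none
Why: Acid-catalysed transacetalisation to methanol (tetrahydropyranyl ether cleavage) under PPTS should free the C8a phenol while the tertiary benzylic cyclobutanol, the aryl silyl ether and the benzyl ethers stay intact.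

**Step 9**
Reactants: 18 the phenol cyclobutanol
Product: 19 2-{(1S,2R,3S,4S)-2-[4-(benzyloxy)-3-methoxyphenyl]-3,4-bis[(benzyloxy)methyl]-1-hydroxycyclobutyl}-3,4-dimethoxy-5-[(triisopropylsilyl)oxy]phenyl trifluoromethanesulfonate
Conditions: PhNTf2, Et3N, DMAP (cat.), CH2Cl2, rt
Reagents that add atoms: N-phenylbis(trifluoromethanesulfonimide), O=S(=O)(N(c1ccccc1)S(=O)(=O)C(F)(F)F)C(F)(F)F
Why: O-Sulfonylation of the phenol with the mild triflyl donor PhNTf2 should be selective because only the phenoxide is nucleophilic enough, the hindered tertiary alcohol remaining free.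

**Step 10**
Reactants: 19 the aryl triflate cyclobutanol
Product: 20 (2S,3S,4R)-4-[4-(benzyloxy)-3-methoxyphenyl]-2,3-bis[(benzyloxy)methyl]-7,8-dimethoxy-6-[(triisopropylsilyl)oxy]-3,4-dihydronaphthalen-1(2H)-one
Conditions: Pd2(dba)3 (2.5 mol%), XPhos (10 mol%), Cs2CO3 (2 equiv), toluene, 80 °C
Reagents that add atoms: none
Why: Zerovalent palladium inserts into the C8a–OTf bond, Cs2CO3 turns the tertiary alcohol into an alkoxide on divalent palladium, and β-carbon elimination, driven by release of cyclobutane strain, breaks C4–C1 to give the C4 ketone and a seven-membered aryl(benzyl)palladacycle. The closest known reaction type is the palladium-catalysed arylative ring opening of tertiary cyclobutanols with aryl halides or triflates, run here intramolecularly so that it becomes a ring expansion. Ring B is closed by C(sp2)–C(sp3) reductive elimination from that palladacycle, which forms C1–C8a and the six-membered ring. No stereocentre is created: β-carbon elimination and reductive elimination both proceed with retention at C1, C2 and C3 are spectators and the carbinol centre disappears, so the all-trans triad of the cyclobutane is carried over and either carbinol epimer would converge. The step needs cleavage of C4–C1 and not C4–C3, which the aryl-stabilised (η3-benzyl) C1–Pd bond should secure, and it needs reductive elimination to outrun β-hydride elimination toward C2, which the bulky biarylphosphine promotes. A carbonate base in toluene should also be mild enough for the benzyl ethers, the aryl silyl ether and the β-benzyloxy ketone of the product.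

**Step 11**
Reactants: 20 the silyl-protected tetralone
Product: 21 (2S,3S,4R)-4-[4-(benzyloxy)-3-methoxyphenyl]-2,3-bis[(benzyloxy)methyl]-6-hydroxy-7,8-dimethoxy-3,4-dihydronaphthalen-1(2H)-one
Conditions: Bu4NF, AcOH, THF, 0 °C
Reagents that add atoms: none
Why: Fluoride-induced cleavage of the aryl silyl ether (Si–F bond formation) should free the C7 phenol, the acetic acid buffer keeping the β-benzyloxy ketone away from basic fluoride or phenoxide.

**Step 12**
Reactants: 21 the phenol tetralone
Product: 22 (6S,7S,8R)-8-(4-hydroxy-3-methoxyphenyl)-6,7-bis(hydroxymethyl)-3,4-dimethoxy-5,6,7,8-tetrahydronaphthalen-2-ol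
Conditions: H2 (1 atm), Pd/C (10%), HCl (cat.), MeOH/EtOAc, rt
Reagents that add atoms: none
Why: Catalytic hydrogenolysis should cleave the three benzyl ethers and, under acid, reduce the electron-rich aryl ketone through its benzylic alcohol to the C4 methylene, leaving the C1, C2 and C3 stereocentres untouched.

**Compound list**

1 | [4-(benzyloxy)-3-methoxyphenyl]acetic acid (O-benzyl ether of homovanillic acid) | COc1cc(CC(=O)O)ccc1OCc1ccccc1 | starting material
2 | trans-2,5-dimethylpyrrolidine (one enantiomer; the structures of 2, 4, 7 and 8 do not show its hand) | CC1CCC(C)N1 | starting material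
3 | [4-(benzyloxy)-3-methoxyphenyl]acetyl chloride | COc1cc(CC(=O)Cl)ccc1OCc1ccccc1 | intermediate
4 | 2-[4-(benzyloxy)-3-methoxyphenyl]-1-(trans-2,5-dimethylpyrrolidin-1-yl)ethan-1-one | COc1cc(CC(=O)N2C(C)CCC2C)ccc1OCc1ccccc1 | intermediate
5 | (E)-1,4-dibromobut-2-ene | BrC/C=C/CBr | starting material
6 | (E)-1,4-bis(benzyloxy)but-2-ene | C(OCc1ccccc1)/C=C/COCc1ccccc1 | intermediate
7 | trans-1-{2-[4-(benzyloxy)-3-methoxyphenyl]ethenylidene}-2,5-dimethylpyrrolidin-1-ium trifluoromethanesulfonate | COc1cc(C=C=[N+]2C(C)CCC2C)ccc1OCc1ccccc1.[O-]S(=O)(=O)C(F)(F)F | intermediate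
8 | trans-1-{(2R,3S,4R)-2-[4-(benzyloxy)-3-methoxyphenyl]-3,4-bis[(benzyloxy)methyl]cyclobutylidene}-2,5-dimethylpyrrolidin-1-ium trifluoromethanesulfonate (same spatial arrangement as 9; the C4 descriptor changes with the priorities) | C1(=[N+]2C(C)CCC2C)[C@@H](c2ccc(OCc3ccccc3)c(OC)c2)[C@H](COCc2ccccc2)[C@H]1COCc1ccccc1.[O-]S(=O)(=O)C(F)(F)F | intermediate
9 | (2R,3S,4S)-2-[4-(benzyloxy)-3-methoxyphenyl]-3,4-bis[(benzyloxy)methyl]cyclobutan-1-one (all-trans) | O=C1[C@@H](c2ccc(OCc3ccccc3)c(OC)c2)[C@H](COCc2ccccc2)[C@H]1COCc1ccccc1 | intermediate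
10 | 3-hydroxy-4,5-dimethoxybenzaldehyde | COc1cc(C=O)cc(O)c1OC | starting material
11 | 3,4-dimethoxy-5-[(triisopropylsilyl)oxy]benzaldehyde | COc1cc(C=O)cc(O[Si](C(C)C)(C(C)C)C(C)C)c1OC | intermediate
12 | 3,4-dimethoxy-5-[(triisopropylsilyl)oxy]phenyl formate | COc1cc(OC=O)cc(O[Si](C(C)C)(C(C)C)C(C)C)c1OC | intermediate
13 | 3,4-dimethoxy-5-[(triisopropylsilyl)oxy]phenol | COc1cc(O)cc(O[Si](C(C)C)(C(C)C)C(C)C)c1OC | intermediate
14 | 2-{3,4-dimethoxy-5-[(triisopropylsilyl)oxy]phenoxy}oxane (racemic) | COc1cc(OC2CCCCO2)cc(O[Si](C(C)C)(C(C)C)C(C)C)c1OC | intermediate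
15 | {2,3-dimethoxy-6-(oxan-2-yloxy)-4-[(triisopropylsilyl)oxy]phenyl}lithium | COc1c([Li])c(OC2CCCCO2)cc(O[Si](C(C)C)(C(C)C)C(C)C)c1OC | intermediate
16 | dichloro{2,3-dimethoxy-6-(oxan-2-yloxy)-4-[(triisopropylsilyl)oxy]phenyl}cerium | COc1c([Ce](Cl)Cl)c(OC2CCCCO2)cc(O[Si](C(C)C)(C(C)C)C(C)C)c1OC | intermediate
17 | (1S,2R,3S,4S)-2-[4-(benzyloxy)-3-methoxyphenyl]-3,4-bis[(benzyloxy)methyl]-1-{2,3-dimethoxy-6-(oxan-2-yloxy)-4-[(triisopropylsilyl)oxy]phenyl}cyclobutan-1-ol (acetal carbon unassigned, two epimers) | O[C@@]1(c2c(OC3CCCCO3)cc(O[Si](C(C)C)(C(C)C)C(C)C)c(OC)c2OC)[C@@H](c2ccc(OCc3ccccc3)c(OC)c2)[C@H](COCc2ccccc2)[C@H]1COCc1ccccc1 | intermediate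
18 | (1S,2R,3S,4S)-2-[4-(benzyloxy)-3-methoxyphenyl]-3,4-bis[(benzyloxy)methyl]-1-{6-hydroxy-2,3-dimethoxy-4-[(triisopropylsilyl)oxy]phenyl}cyclobutan-1-ol | O[C@@]1(c2c(O)cc(O[Si](C(C)C)(C(C)C)C(C)C)c(OC)c2OC)[C@@H](c2ccc(OCc3ccccc3)c(OC)c2)[C@H](COCc2ccccc2)[C@H]1COCc1ccccc1 | intermediate
19 | 2-{(1S,2R,3S,4S)-2-[4-(benzyloxy)-3-methoxyphenyl]-3,4-bis[(benzyloxy)methyl]-1-hydroxycyclobutyl}-3,4-dimethoxy-5-[(triisopropylsilyl)oxy]phenyl trifluoromethanesulfonate | O[C@@]1(c2c(OS(=O)(=O)C(F)(F)F)cc(O[Si](C(C)C)(C(C)C)C(C)C)c(OC)c2OC)[C@@H](c2ccc(OCc3ccccc3)c(OC)c2)[C@H](COCc2ccccc2)[C@H]1COCc1ccccc1 | intermediate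
20 | (2S,3S,4R)-4-[4-(benzyloxy)-3-methoxyphenyl]-2,3-bis[(benzyloxy)methyl]-7,8-dimethoxy-6-[(triisopropylsilyl)oxy]-3,4-dihydronaphthalen-1(2H)-one | COc1cc([C@@H]2c3cc(O[Si](C(C)C)(C(C)C)C(C)C)c(OC)c(OC)c3C(=O)[C@H](COCc3ccccc3)[C@H]2COCc2ccccc2)ccc1OCc1ccccc1 | intermediate
21 | (2S,3S,4R)-4-[4-(benzyloxy)-3-methoxyphenyl]-2,3-bis[(benzyloxy)methyl]-6-hydroxy-7,8-dimethoxy-3,4-dihydronaphthalen-1(2H)-one | COc1cc([C@@H]2c3cc(O)c(OC)c(OC)c3C(=O)[C@H](COCc3ccccc3)[C@H]2COCc2ccccc2)ccc1OCc1ccccc1 | intermediate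
22 | (6S,7S,8R)-8-(4-hydroxy-3-methoxyphenyl)-6,7-bis(hydroxymethyl)-3,4-dimethoxy-5,6,7,8-tetrahydronaphthalen-2-ol | COc1cc([C@@H]2c3cc(O)c(OC)c(OC)c3C[C@H](CO)[C@H]2CO)ccc1O | target

**Step count**

Total: 12 steps. Longest linear sequence: 9 steps (steps 4 to 12, from aldehyde 10 to target 22).

**Steps most likely to fail**

1. Step 10 (ring expansion). What may go wrong: β-hydride elimination toward C2 from the benzylic palladium intermediate, opening of the C4–C3 bond in place of C4–C1, or protonation of the ring-opened species before the C1–C8a bond forms. Fallback, a radical ring expansion in place of the organopalladium one: it sets out from ketone 9. Commercial 2,3-dimethoxyphenol is silylated (TIPSCl, imidazole) to (2,3-dimethoxyphenoxy)tri(propan-2-yl)silane F1, which is lithiated next to its methoxy group (n-BuLi, TMEDA, THF, 0 °C) to the aryllithium F2, transmetalated with CeCl3 to the arylcerium dichloride F3 and added to 9 to give the C8a–H cyclobutanol F4. The known oxidative ring expansion of 1-arylcyclobutanols to 1-tetralones (AgNO3 cat., K2S2O8, CH2Cl2/H2O) would then proceed by alkoxy-radical β-scission to the benzylic C1 radical, cyclisation onto C8a and rearomatisation. It comes back to the route at tetralone 20; C1 would then be set by the neighbouring C2 substituent (aryl trans) and no longer by retention.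

2. Step 3 (keteniminium cycloaddition). What may go wrong: poor facial selectivity of the hindered chiral keteniminium, or sluggish addition to the internal alkene that is deactivated by two allylic ether groups. Fallback, a racemic cycloaddition followed by resolution: it sets out from acid 1 by way of acid chloride 3. Dimethylamine gives 2-[4-(benzyloxy)-3-methoxyphenyl]-N,N-dimethylacetamide F5; Tf2O and 2,4,6-collidine convert it into the small, more reactive keteniminium triflate F6, which adds to alkene 6 to give the racemic cyclobutaniminium triflate F7 and, after hydrolysis, the racemic all-trans ketone, that is 9 together with its enantiomer F8. Preparative chromatography on a chiral stationary phase separates the two, and the route is rejoined at ketone 9.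

3. Step 7 (metalation and addition). What may go wrong: lithiation at the wrong ring position, or incomplete addition to the ketone because of the bulk of the ortho acetal. Fallback, halogen–metal exchange with a smaller protecting group that is removed without acid: it sets out from phenol 13. NBS brominates the ortho position that is not shielded by the silyl ether to give 2-bromo-3,4-dimethoxy-5-[(triisopropylsilyl)oxy]phenol F9; allyl bromide and K2CO3 give the allyl ether F10. Bromine–lithium exchange (n-BuLi, THF, −78 °C) gives the aryllithium F11, CeCl3 the arylcerium dichloride F12, and addition to ketone 9 the O-allyl cyclobutanol F13. Pd(PPh3)4 and morpholine remove the allyl group under neutral conditions and return to the route at phenol 18, which also bypasses the acid of step 8.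

**Further compounds**

F1 | step 10 | (2,3-dimethoxyphenoxy)tri(propan-2-yl)silane | COc1cccc(O[Si](C(C)C)(C(C)C)C(C)C)c1OC
F2 | step 10 | {2,3-dimethoxy-4-[(triisopropylsilyl)oxy]phenyl}lithium | COc1c([Li])ccc(O[Si](C(C)C)(C(C)C)C(C)C)c1OC
F3 | step 10 | dichloro{2,3-dimethoxy-4-[(triisopropylsilyl)oxy]phenyl}cerium | COc1c([Ce](Cl)Cl)ccc(O[Si](C(C)C)(C(C)C)C(C)C)c1OC
F4 | step 10 | (1S,2R,3S,4S)-2-[4-(benzyloxy)-3-methoxyphenyl]-3,4-bis[(benzyloxy)methyl]-1-{2,3-dimethoxy-4-[(triisopropylsilyl)oxy]phenyl}cyclobutan-1-ol | O[C@@]1(c2ccc(O[Si](C(C)C)(C(C)C)C(C)C)c(OC)c2OC)[C@@H](c2ccc(OCc3ccccc3)c(OC)c2)[C@H](COCc2ccccc2)[C@H]1COCc1ccccc1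
F5 | step 3 | 2-[4-(benzyloxy)-3-methoxyphenyl]-N,N-dimethylacetamide | COc1cc(CC(=O)N(C)C)ccc1OCc1ccccc1
F6 | step 3 | N-{2-[4-(benzyloxy)-3-methoxyphenyl]ethenylidene}-N-methylmethanaminium trifluoromethanesulfonate | COc1cc(C=C=[N+](C)C)ccc1OCc1ccccc1.[O-]S(=O)(=O)C(F)(F)F
F7 | step 3 | N-{2-[4-(benzyloxy)-3-methoxyphenyl]-3,4-bis[(benzyloxy)methyl]cyclobutylidene}-N-methylmethanaminium trifluoromethanesulfonate (racemic, all-trans; one enantiomer drawn) | C[N+](C)=C1[C@@H](c2ccc(OCc3ccccc3)c(OC)c2)[C@H](COCc2ccccc2)[C@H]1COCc1ccccc1.[O-]S(=O)(=O)C(F)(F)F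
F8 | step 3 | (2S,3R,4R)-2-[4-(benzyloxy)-3-methoxyphenyl]-3,4-bis[(benzyloxy)methyl]cyclobutan-1-one (enantiomer of 9) | O=C1[C@H](c2ccc(OCc3ccccc3)c(OC)c2)[C@@H](COCc2ccccc2)[C@@H]1COCc1ccccc1
F9 | step 7 | 2-bromo-3,4-dimethoxy-5-[(triisopropylsilyl)oxy]phenol | COc1c(Br)c(O)cc(O[Si](C(C)C)(C(C)C)C(C)C)c1OC
F10 | step 7 | 2-bromo-3,4-dimethoxy-1-(prop-2-en-1-yloxy)-5-[(triisopropylsilyl)oxy]benzene | COc1c(Br)c(OCC=C)cc(O[Si](C(C)C)(C(C)C)C(C)C)c1OC
F11 | step 7 | {2,3-dimethoxy-6-(prop-2-en-1-yloxy)-4-[(triisopropylsilyl)oxy]phenyl}lithium | COc1c([Li])c(OCC=C)cc(O[Si](C(C)C)(C(C)C)C(C)C)c1OC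
F12 | step 7 | dichloro{2,3-dimethoxy-6-(prop-2-en-1-yloxy)-4-[(triisopropylsilyl)oxy]phenyl}cerium | COc1c([Ce](Cl)Cl)c(OCC=C)cc(O[Si](C(C)C)(C(C)C)C(C)C)c1OC
F13 | step 7 | (1S,2R,3S,4S)-2-[4-(benzyloxy)-3-methoxyphenyl]-3,4-bis[(benzyloxy)methyl]-1-{2,3-dimethoxy-6-(prop-2-en-1-yloxy)-4-[(triisopropylsilyl)oxy]phenyl}cyclobutan-1-ol | O[C@@]1(c2c(OCC=C)cc(O[Si](C(C)C)(C(C)C)C(C)C)c(OC)c2OC)[C@@H](c2ccc(OCc3ccccc3)c(OC)c2)[C@H](COCc2ccccc2)[C@H]1COCc1ccccc1
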